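**Retrosynthetic overview** (locants C1–C6 as in plakortolides: C1 lactone C=O, C3 = CH–OO, C4 = C(CH3)–O, C6 = C(CH3)(chain)–OO)
1. Target 15 ⇐ iodolactone 14 (C5–I to C5–H) ⇐ dioxine-acetic acid 13. The γ-lactone is the second ring, closed by 5-exo attack of the carboxylate on C4=C5 (cis-fusion).
2. 13 ⇐ (3E,5E)-diene acid 12 + O2. The 1,2-dioxine is the first ring, closed in one [4+2] addition of singlet oxygen; the E,E geometry fixes C3 relative to C6.
3. Absolute configuration: the lactonisation is run as a catalytic kinetic resolution that takes only (3S,6R)-13.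
4. 12 ⇐ alkyne 5 (carboalumination, 5E alkene) + (E)-4-iodopent-3-enoic acid 9 (Negishi coupling, C4–C5 bond).
5. 5 ⇐ PhMgBr + 1,10-dibromodecane + acetylide; 9 ⇐ pent-3-yn-1-ol.

Assumption: the cinchona catalyst is taken as the pseudoenantiomer matched to (3S,6R)-13; one calibration run, showing which enantiomer cyclises faster, settles the choice.

**Route**

Step 1
Reactants: 1 1,10-dibromodecane (3 equiv); 2 phenylmagnesium bromide (PhMgBr)
Product: 3 (10-bromodecyl)benzene
Conditions: Li2CuCl4 (3 mol%), THF, 0 °C → rt; excess 1 recovered by distillation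
Reagents that add atoms: none
Why: Kochi copper-catalysed Grignard–alkyl bromide cross-coupling, held at mono-substitution by the excess of dibromide; no stereocentre is formed.

Step 2
Reactants: 3 (10-bromodecyl)benzene; 4 lithium acetylide–ethylenediamine complex (LiC≡CH·H2NCH2CH2NH2)
Product: 5 12-phenyldodec-1-yne
Conditions: DMSO, 10 °C → rt
Reagents that add atoms: none
Why: SN2 alkylation of an acetylide by a primary bromide in a dipolar aprotic solvent, the standard route to terminal alkynes.

Step 3
Reactants: 6 pent-3-yn-1-ol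
Product: 8 (E)-4-iodopent-3-en-1-ol, via alkenylzirconocene 7 (not isolated)
Conditions: Cp2Zr(H)Cl (2.5 equiv), THF, rt → 40 °C; then I2 (1.2 equiv), 0 °C; aq. Na2S2O3
Reagents that add atoms: iodine, II
Why: Hydrozirconation (syn H–Zr addition, first equivalent spent on the OH) equilibrates zirconium onto the methyl-bearing alkyne carbon, and iodinolysis of the C–Zr bond with retention gives the E vinyl iodide.

Step 4
Reactants: 8 (E)-4-iodopent-3-en-1-ol
Product: 9 (E)-4-iodopent-3-enoic acid
Conditions: TEMPO (20 mol%), PhI(OAc)2 (2.2 equiv), MeCN/H2O 1:1, rt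
Reagents that add atoms: water, O
Why: Oxoammonium (TEMPO) oxidation of the primary alcohol through the aldehyde hydrate to the acid under nearly neutral conditions, which leave the vinyl iodide and the position of the alkene untouched.

Step 5
Reactants: 5 12-phenyldodec-1-yne; 9 (E)-4-iodopent-3-enoic acid
Product: 12 (3E,5E)-4,6-dimethyl-16-phenylhexadeca-3,5-dienoic acid, via alkenylalane 10 (not isolated), via aluminium carboxylate 11 (not isolated)
Conditions: 5, Me3Al (2.0 equiv), Cp2ZrCl2 (20 mol%), CH2Cl2, 0 °C → rt, volatiles removed; 9 + Me3Al (1.0 equiv), THF, 0 °C; combine, ZnCl2 (30 mol%), Pd(PPh3)4 (5 mol%), THF, rt; aq. HCl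
Reagents that add atoms: trimethylaluminium, C[Al](C)C
Why: Negishi zirconium-catalysed syn carboalumination sets the 5E alkene (CH3 and Al cis), and the zinc-assisted palladium-catalysed Negishi cross-coupling with the E vinyl iodide proceeds with retention at both sp2 carbons, so the 3E,5E diene results.

Step 6
Reactants: 12 (3E,5E)-4,6-dimethyl-16-phenylhexadeca-3,5-dienoic acid
Product: 13 rac-2-[(3S,6R)-4,6-dimethyl-6-(10-phenyldecyl)-3,6-dihydro-1,2-dioxin-3-yl]acetic acid
Conditions: O2, 5,10,15,20-tetraphenylporphyrin (0.5 mol%), CH2Cl2, −20 °C, white LED; quick silica filtration at 0 °C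
Reagents that add atoms: dioxygen, O=O
Why: Dye-sensitised singlet-oxygen Diels–Alder reaction ([4+2]) on the s-cis 3E,5E diene forms both C–O bonds suprafacially, so the two outward groups (CH2CO2H on C3, phenyldecyl on C6) end up cis and C3/C6 are set together as the racemic (3S,6R)/(3R,6S) pair, with ene hydroperoxides as the expected by-products.

Step 7
Reactants: 13 rac-2-[(3S,6R)-4,6-dimethyl-6-(10-phenyldecyl)-3,6-dihydro-1,2-dioxin-3-yl]acetic acid
Product: 14 (3R,4S,4aR,7aS)-4-iodo-3,4a-dimethyl-3-(10-phenyldecyl)hexahydrofuro[3,2-c][1,2]dioxin-6-one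
Conditions: (DHQD)2PHAL or (DHQ)2PHAL (hydroquinidine or hydroquinine 1,4-phthalazinediyl diether, 10 mol%, the pseudoenantiomer that gives 14), N-iodosuccinimide (0.45 equiv), CHCl3/hexane 1:1, −40 °C; aq. Na2S2O3; unreacted acid removed on silica
Reagents that add atoms: N-iodosuccinimide, O=C1CCC(=O)N1I
Why: Proposed new method: iodolactonisation is a 5-exo anti addition in which the carboxylate on the C3 arm attacks C4 from its own face while iodine takes C5 from the opposite face, which gives the cis-fused lactone and sets C4 and C5 from C3; the protonated cinchona bis-ether holds the carboxylate as a chiral ion pair and delivers I+, so only the enantiomer of 13 whose alkene face anti to the arm fits the catalyst cyclises fast, and the reaction, stopped below 50% conversion, is a kinetic resolution that passes on only (3S,6R)-13 while the (3R,6S)-acid stays behind; the closest known reactions are (DHQD)2PHAL- or (DHQ)2PHAL-catalysed enantioselective halolactonisations of alkenoic acids, kinetic resolutions by catalytic halocyclisation, and the racemic iodolactonisation of ring-alkenyl acetic acids.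

Step 8
Reactants: 14 (3R,4S,4aR,7aS)-4-iodo-3,4a-dimethyl-3-(10-phenyldecyl)hexahydrofuro[3,2-c][1,2]dioxin-6-one
Product: 15 (3R,4aS,7aS)-3,4a-dimethyl-3-(10-phenyldecyl)hexahydrofuro[3,2-c][1,2]dioxin-6-one (CNP0407146.3)
Conditions: Bu3SnH (3 equiv), Et3B (0.3 equiv), air, toluene, 0 °C
Reagents that add atoms: none
Why: Tin hydride radical-chain dehalogenation, in which the C5 radical is trapped by concentrated Bu3SnH faster than it can attack the neighbouring O–O bond, and since C5 becomes CH2 no stereocentre is touched.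

**Compound list**
1 | 1,10-dibromodecane | BrCCCCCCCCCCBr | starting material
2 | phenylmagnesium bromide (PhMgBr) | Br[Mg]c1ccccc1 | starting material
3 | (10-bromodecyl)benzene | BrCCCCCCCCCCc1ccccc1 | intermediate
4 | lithium acetylide–ethylenediamine complex (LiC≡CH·H2NCH2CH2NH2) | [Li+].[C-]#C.NCCN | starting material
5 | 12-phenyldodec-1-yne | C#CCCCCCCCCCCc1ccccc1 | intermediate
6 | pent-3-yn-1-ol | CC#CCCO | starting material
7 | alkenylzirconocene Cp2(Cl)Zr–C(CH3)=CH–CH2CH2–O–Zr(Cl)Cp2, 2E (Zr trans to the CH2CH2O arm) | C/C(=C\CCO[Zr](Cl)(C1C=CC=C1)C1C=CC=C1)[Zr](Cl)(C1C=CC=C1)C1C=CC=C1 | intermediate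
8 | (E)-4-iodopent-3-en-1-ol | OCC/C=C(\C)I | intermediate
9 | (E)-4-iodopent-3-enoic acid | OC(=O)C/C=C(\C)I | intermediate
10 | [(1E)-2-methyl-12-phenyldodec-1-en-1-yl]dimethylalumane | C[Al](C)/C=C(\C)CCCCCCCCCCc1ccccc1 | intermediate
11 | dimethylaluminium (3E)-4-iodopent-3-enoate | C[Al](C)OC(=O)C/C=C(\C)I | intermediate
12 | (3E,5E)-4,6-dimethyl-16-phenylhexadeca-3,5-dienoic acid | OC(=O)C/C=C(\C)/C=C(\C)CCCCCCCCCCc1ccccc1 | intermediate
13 | rac-2-[(3S,6R)-4,6-dimethyl-6-(10-phenyldecyl)-3,6-dihydro-1,2-dioxin-3-yl]acetic acid (racemate, CH2CO2H cis to the chain; SMILES shows the 3S,6R enantiomer that is carried on) | C[C@@]1(CCCCCCCCCCc2ccccc2)C=C(C)[C@H](CC(=O)O)OO1 | intermediate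
14 | (3R,4S,4aR,7aS)-4-iodo-3,4a-dimethyl-3-(10-phenyldecyl)hexahydrofuro[3,2-c][1,2]dioxin-6-one (iodine on C5, trans to the lactone oxygen) | C[C@@]1(CCCCCCCCCCc2ccccc2)[C@@H](I)[C@]2(C)OC(=O)C[C@@H]2OO1 | intermediate
15 | (3R,4aS,7aS)-3,4a-dimethyl-3-(10-phenyldecyl)hexahydrofuro[3,2-c][1,2]dioxin-6-one (3S,4S,6R in plakortolide numbering) | C[C@@]1(CCCCCCCCCCc2ccccc2)C[C@]2(C)OC(=O)C[C@@H]2OO1 | target

**Totals**
Total step count: 8. Longest linear sequence: 6 steps (1 → 2 → 5 → 6 → 7 → 8, or 3 → 4 → 5 → 6 → 7 → 8).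

**Steps most likely to fail, with fallbacks**

Risk at step 7: the selectivity factor of the kinetic resolution is unknown, and the basic quinuclidine could open the peroxide (Kornblum–DeLaMare). The fallback sets out from 13 and comes back at 14. Racemic 13 is coupled with (S)-1-phenylethylamine (EDC·HCl, HOBt, CH2Cl2, 0 °C) to give two diastereomeric amides, 2-[(3S,6R)-4,6-dimethyl-6-(10-phenyldecyl)-3,6-dihydro-1,2-dioxin-3-yl]-N-[(1S)-1-phenylethyl]acetamide F3 and 2-[(3R,6S)-4,6-dimethyl-6-(10-phenyldecyl)-3,6-dihydro-1,2-dioxin-3-yl]-N-[(1S)-1-phenylethyl]acetamide F4. These are separated on silica or by preparative HPLC. F3 is then treated with I2 in THF/H2O at 0 °C: O-cyclisation of the amide gives an iminolactone whose hydrolysis releases the amine and delivers 14 as one enantiomer.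

Risk at step 6: the inside methyl on C6 hinders the s-cis conformer, so the ene reaction at the allylic CH3 and CH2 groups may outrun the [4+2] addition. The fallback sets out from 12 and comes back at 13. Singlet oxygen is replaced by ground-state O2 added through the diene radical cation (tris(4-bromophenyl)aminium hexachloroantimonate, (4-BrC6H4)3N·SbCl6, 5 mol%, O2, CH2Cl2, −78 °C). This cation-radical chain cycloaddition is known to give 1,2-dioxenes from hindered dienes that give ene products with singlet oxygen. It is stepwise, so some trans isomer may form and is removed on silica. It makes no new compound (F0).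

Risk at step 5: the unprotected carboxylate and residual Me3Al may give protodealumination or methyl transfer instead of the alkenyl coupling. The fallback sets out from 5 (together with zirconocene 7, made from 6 as in step 3) and comes back at 12, with the polarity of the coupling reversed. The carboalumination of 5 is quenched with I2 to give (E)-1-iodo-2-methyl-12-phenyldodec-1-ene F1. F1 is coupled (Pd(PPh3)4, ZnCl2, THF, rt) with 7, used without iodinolysis, to give (3E,5E)-4,6-dimethyl-16-phenylhexadeca-3,5-dien-1-ol F2. TEMPO/PhI(OAc)2 oxidation of F2 (MeCN/H2O) then gives 12.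

**Further compounds**
F1 | step 5 | (E)-1-iodo-2-methyl-12-phenyldodec-1-ene | I/C=C(\C)CCCCCCCCCCc1ccccc1
F2 | step 5 | (3E,5E)-4,6-dimethyl-16-phenylhexadeca-3,5-dien-1-ol | OCC/C=C(\C)/C=C(\C)CCCCCCCCCCc1ccccc1
F0 | step 6 | none | none
F3 | step 7 | 2-[(3S,6R)-4,6-dimethyl-6-(10-phenyldecyl)-3,6-dihydro-1,2-dioxin-3-yl]-N-[(1S)-1-phenylethyl]acetamide | C[C@@]1(CCCCCCCCCCc2ccccc2)C=C(C)[C@H](CC(=O)N[C@@H](C)c2ccccc2)OO1
F4 | step 7 | 2-[(3R,6S)-4,6-dimethyl-6-(10-phenyldecyl)-3,6-dihydro-1,2-dioxin-3-yl]-N-[(1S)-1-phenylethyl]acetamide | C[C@]1(CCCCCCCCCCc2ccccc2)C=C(C)[C@@H](CC(=O)N[C@@H](C)c2ccccc2)OO1
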